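The route rests on opening the pyranone of the 2-(4-methoxyphenyl)chromone unit at C4–C4a and O1–C2. In ring A of that unit, O5 and O7 flank C6, the carbon bonded to C3 of the second chromone; with both oxygens as methyl ethers the parent phenol is symmetric, so its two ortho C–H carbons (future C4a and C8) are identical and a thermal condensation with ethyl 4-methoxybenzoylacetate can only build the 6-linked biflavone, closing the last ring and forming two skeletal bonds in one operation. The precursor is the complete second chromone carrying a 4-hydroxy-2,6-dimethoxyphenyl group at C3 and an isopropyl-masked 4-hydroxyphenyl group at C2.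

Key step: step 8

Remark: the target structure defines no configuration at the hindered biaryl axis between the two chromones, so no axial stereocontrol is planned. Unit 1 is the 2-(4-methoxyphenyl)chromone, unit 2 the 2-(4-hydroxyphenyl)chromone.

Step 1
Reactants: 1 4-hydroxy-2,6-dimethoxybenzaldehyde
Product: 2 4-(benzyloxy)-2,6-dimethoxybenzaldehyde
Conditions: BnBr, K2CO3, DMF, 60 °C
Reagents that add atoms: benzyl bromide, BrCc1ccccc1
Why: Williamson ether synthesis; the acidic para-formyl phenoxide is the only nucleophile present, so O-benzylation should be clean.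

Step 2
Reactants: 2 4-(benzyloxy)-2,6-dimethoxybenzaldehyde
Product: 4 2-[4-(benzyloxy)-2,6-dimethoxyphenyl]acetaldehyde, via methyl enol ether 3 (not isolated)
Conditions: Ph3P(CH2OMe)Cl, KOtBu, THF, 0 °C to rt; then 2 M aq HCl, THF, rt
Reagents that add atoms: (methoxymethyl)triphenylphosphonium chloride, COC[P+](c1ccccc1)(c1ccccc1)c1ccccc1.[Cl-]; water, O
Why: Wittig methoxymethylenation gives the enol ether, whose electron-rich double bond is protonated easily, so mild aqueous acid should release the one-carbon-homologated aldehyde, which is oxidised at once to avoid self-condensation.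

Step 3
Reactants: 4 2-[4-(benzyloxy)-2,6-dimethoxyphenyl]acetaldehyde
Product: 5 2-[4-(benzyloxy)-2,6-dimethoxyphenyl]acetic acid
Conditions: NaClO2, NaH2PO4, 2-methyl-2-butene (excess), t-BuOH/H2O, 0 °C to rt
Reagents that add atoms: sodium chlorite, [Na+].[O-]Cl=O
Why: Pinnick oxidation; chlorous acid oxidises only the aldehyde, and the excess alkene traps hypochlorous acid before it can chlorinate the electron-rich ring.

Step 4
Reactants: 5 2-[4-(benzyloxy)-2,6-dimethoxyphenyl]acetic acid; 6 3,5-dimethoxyphenol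
Product: 7 2-[4-(benzyloxy)-2,6-dimethoxyphenyl]-1-(2-hydroxy-4,6-dimethoxyphenyl)ethan-1-one
Conditions: 6 (1.5 equiv), BF3·OEt2 (as solvent), 70 °C
Reagents that add atoms: none
Why: Friedel–Crafts acylation of a phenol by an arylacetic acid in BF3·OEt2 (the standard deoxybenzoin synthesis); boron bound to the phenol oxygen should steer the acyl group to the carbon next to the hydroxyl, and water is the only co-product.

Step 5
Reactants: 7 2-[4-(benzyloxy)-2,6-dimethoxyphenyl]-1-(2-hydroxy-4,6-dimethoxyphenyl)ethan-1-one; 8 4-(propan-2-yloxy)benzoic acid (4-isopropoxybenzoic acid)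
Product: 9 2-{2-[4-(benzyloxy)-2,6-dimethoxyphenyl]acetyl}-3,5-dimethoxyphenyl 4-(propan-2-yloxy)benzoate
Conditions: DCC, DMAP (cat.), CH2Cl2, rt
Reagents that add atoms: none
Why: Steglich esterification; DCC activates the acid and DMAP transfers the aroyl group to the hydrogen-bonded phenol, the only hydroxyl in 7.

Step 6
Reactants: 9 2-{2-[4-(benzyloxy)-2,6-dimethoxyphenyl]acetyl}-3,5-dimethoxyphenyl 4-(propan-2-yloxy)benzoate
Product: 11 3-[4-(benzyloxy)-2,6-dimethoxyphenyl]-5,7-dimethoxy-2-[4-(propan-2-yloxy)phenyl]-4H-chromen-4-one, via triaryl 1,3-diketone 10 (not isolated)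
Conditions: LiN(SiMe3)2 (2.5 equiv), THF, −20 °C to rt, AcOH quench; then TsOH·H2O (cat.), toluene, 80 °C
Reagents that add atoms: none
Why: Baker–Venkataraman rearrangement, in which the enolate of the benzylic ketone takes the aroyl group from the neighbouring ester through a six-membered transition state, followed by acid-catalysed cyclodehydration of the freed phenol onto the aroyl ketone to close the 2,3-diarylchromone.

Step 7
Reactants: 11 3-[4-(benzyloxy)-2,6-dimethoxyphenyl]-5,7-dimethoxy-2-[4-(propan-2-yloxy)phenyl]-4H-chromen-4-one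
Product: 12 3-(4-hydroxy-2,6-dimethoxyphenyl)-5,7-dimethoxy-2-[4-(propan-2-yloxy)phenyl]-4H-chromen-4-one
Conditions: H2 (1 atm), 10% Pd/C, EtOAc/MeOH, rt
Reagents that add atoms: none
Why: Hydrogenolysis of the aryl benzyl ether; the tetrasubstituted, diaryl-flanked chromone double bond and the isopropyl and methyl ethers should not be touched at 1 atm and rt.

Step 8
Reactants: 12 3-(4-hydroxy-2,6-dimethoxyphenyl)-5,7-dimethoxy-2-[4-(propan-2-yloxy)phenyl]-4H-chromen-4-one; 13 ethyl 3-(4-methoxyphenyl)-3-oxopropanoate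
Product: 16 6-{5,7-dimethoxy-4-oxo-2-[4-(propan-2-yloxy)phenyl]-4H-chromen-3-yl}-5,7-dimethoxy-2-(4-methoxyphenyl)-4H-chromen-4-one (5,5''-di-O-methyl-4'''-O-isopropylstephaflavone B), via aroylketene 14 (not isolated), via hydroxyaryl diketone 15 (not isolated)
Conditions: 13 (4 equiv, portionwise), neat melt, 240 °C, N2 stream (EtOH and H2O swept out)
Reagents that add atoms: none
Why: At about 240 °C ketoester 13 should lose ethanol to give aroylketene 14, which C-acylates the phloroglucinol-type ring of 12 at a carbon next to the free hydroxyl, forming C4–C4a and giving the ortho-hydroxyaryl 1,3-diketone 15. The phenol oxygen of 15 then adds to the 4-methoxyphenyl ketone in a 6-exo-trig closure and the hemiketal loses water, forming O1–C2 and the pyranone of unit 1. The closest known reaction type is the Mentzer pyrone synthesis, the thermal, acid-free condensation of phenols with beta-ketoesters to chromones (Simonis variant). No stereocentre is formed. Chromone must win over the Pechmann coumarin, which the absence of acid should secure because the ester carbon, as the ketene, and not the ketone is then the electrophile that bonds to the ring. The 6- rather than 8-linkage is fixed by the substrate, since the para carbon is blocked by unit 2 and the two open ortho carbons, each between OH and OMe, are related by symmetry.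

Step 9
Reactants: 16 6-{5,7-dimethoxy-4-oxo-2-[4-(propan-2-yloxy)phenyl]-4H-chromen-3-yl}-5,7-dimethoxy-2-(4-methoxyphenyl)-4H-chromen-4-one
Product: 17 stephaflavone B, 5-hydroxy-6-[5-hydroxy-2-(4-hydroxyphenyl)-7-methoxy-4-oxo-4H-chromen-3-yl]-7-methoxy-2-(4-methoxyphenyl)-4H-chromen-4-one
Conditions: BCl3 (8 equiv), CH2Cl2, −78 to 0 °C; then aq HCl/MeOH
Reagents that add atoms: none
Why: Lewis-acid ether cleavage; BCl3 chelated to each C4 carbonyl should remove the methyl of the peri 5-methoxy group and should also cleave the secondary isopropyl ether, while the unchelated 7-methoxy groups of both chromones and the 4-methoxyphenyl ether are inert at this temperature.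

Compound list
1 | 4-hydroxy-2,6-dimethoxybenzaldehyde | COc1cc(O)cc(OC)c1C=O | starting material
2 | 4-(benzyloxy)-2,6-dimethoxybenzaldehyde | COc1cc(OCc2ccccc2)cc(OC)c1C=O | intermediate
3 | 5-(benzyloxy)-1,3-dimethoxy-2-(2-methoxyethenyl)benzene (E/Z mixture, geometry irrelevant) | COC=Cc1c(OC)cc(OCc2ccccc2)cc1OC | intermediate
4 | 2-[4-(benzyloxy)-2,6-dimethoxyphenyl]acetaldehyde | COc1cc(OCc2ccccc2)cc(OC)c1CC=O | intermediate
5 | 2-[4-(benzyloxy)-2,6-dimethoxyphenyl]acetic acid | COc1cc(OCc2ccccc2)cc(OC)c1CC(=O)O | intermediate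
6 | 3,5-dimethoxyphenol | COc1cc(O)cc(OC)c1 | starting material
7 | 2-[4-(benzyloxy)-2,6-dimethoxyphenyl]-1-(2-hydroxy-4,6-dimethoxyphenyl)ethan-1-one | COc1cc(O)c(C(=O)Cc2c(OC)cc(OCc3ccccc3)cc2OC)c(OC)c1 | intermediate
8 | 4-(propan-2-yloxy)benzoic acid | CC(C)Oc1ccc(C(=O)O)cc1 | starting material
9 | 2-{2-[4-(benzyloxy)-2,6-dimethoxyphenyl]acetyl}-3,5-dimethoxyphenyl 4-(propan-2-yloxy)benzoate | COc1cc(OC(=O)c2ccc(OC(C)C)cc2)c(C(=O)Cc2c(OC)cc(OCc3ccccc3)cc2OC)c(OC)c1 | intermediate
10 | 2-[4-(benzyloxy)-2,6-dimethoxyphenyl]-1-(2-hydroxy-4,6-dimethoxyphenyl)-3-[4-(propan-2-yloxy)phenyl]propane-1,3-dione (racemic, enolisable methine) | COc1cc(O)c(C(=O)C(C(=O)c2ccc(OC(C)C)cc2)c2c(OC)cc(OCc3ccccc3)cc2OC)c(OC)c1 | intermediate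
11 | 3-[4-(benzyloxy)-2,6-dimethoxyphenyl]-5,7-dimethoxy-2-[4-(propan-2-yloxy)phenyl]-4H-chromen-4-one | COc1cc(OCc2ccccc2)cc(OC)c1-c1c(-c2ccc(OC(C)C)cc2)oc2cc(OC)cc(OC)c2c1=O | intermediate
12 | 3-(4-hydroxy-2,6-dimethoxyphenyl)-5,7-dimethoxy-2-[4-(propan-2-yloxy)phenyl]-4H-chromen-4-one | COc1cc(O)cc(OC)c1-c1c(-c2ccc(OC(C)C)cc2)oc2cc(OC)cc(OC)c2c1=O | intermediate
13 | ethyl 3-(4-methoxyphenyl)-3-oxopropanoate | CCOC(=O)CC(=O)c1ccc(OC)cc1 | starting material
14 | (4-methoxybenzoyl)ketene | COc1ccc(C(=O)C=C=O)cc1 | intermediate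
15 | 3-{4-hydroxy-2,6-dimethoxy-3-[3-(4-methoxyphenyl)-3-oxopropanoyl]phenyl}-5,7-dimethoxy-2-[4-(propan-2-yloxy)phenyl]-4H-chromen-4-one | COc1ccc(C(=O)CC(=O)c2c(O)cc(OC)c(-c3c(-c4ccc(OC(C)C)cc4)oc4cc(OC)cc(OC)c4c3=O)c2OC)cc1 | intermediate
16 | 6-{5,7-dimethoxy-4-oxo-2-[4-(propan-2-yloxy)phenyl]-4H-chromen-3-yl}-5,7-dimethoxy-2-(4-methoxyphenyl)-4H-chromen-4-one | COc1ccc(-c2cc(=O)c3c(OC)c(-c4c(-c5ccc(OC(C)C)cc5)oc5cc(OC)cc(OC)c5c4=O)c(OC)cc3o2)cc1 | intermediate
17 | stephaflavone B, 5-hydroxy-6-[5-hydroxy-2-(4-hydroxyphenyl)-7-methoxy-4-oxo-4H-chromen-3-yl]-7-methoxy-2-(4-methoxyphenyl)-4H-chromen-4-one | COc1ccc(-c2cc(=O)c3c(O)c(-c4c(-c5ccc(O)cc5)oc5cc(OC)cc(O)c5c4=O)c(OC)cc3o2)cc1 | target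

Total step count: 9
Longest linear sequence: 9 steps (1 to 17)

Steps most likely to fail

Step 8. At 240 °C the ketoester may self-condense or decarboxylate faster than it acylates the hindered, high-melting phenol, acylation may stop at oxygen, or long heating may degrade the material. The fallback sets out from 12 and comes back at 16, building the same two bonds stepwise by the chalcone route. Friedel–Crafts acetylation of 12 (AcOH, BF3·OEt2, 80 °C) should give, again as one isomer by symmetry, 3-(3-acetyl-4-hydroxy-2,6-dimethoxyphenyl)-5,7-dimethoxy-2-[4-(propan-2-yloxy)phenyl]-4H-chromen-4-one F1. Claisen–Schmidt condensation with 4-methoxybenzaldehyde (KOH, EtOH, rt) should give the 2'-hydroxychalcone 3-{4-hydroxy-2,6-dimethoxy-3-[(2E)-3-(4-methoxyphenyl)prop-2-enoyl]phenyl}-5,7-dimethoxy-2-[4-(propan-2-yloxy)phenyl]-4H-chromen-4-one F2. Oxidative cyclisation with catalytic I2 in DMSO at 130 °C should then close the pyranone and deliver 16.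

Step 4. The benzyl group may be lost or may migrate under the hot Lewis acid, and acylation may occur para to the hydroxyl or on the electron-rich ring of the acid itself. The fallback sets out from 5 and comes back at 7, using a symmetric arene under mild conditions and then a chelation-controlled demethylation. Acid 5 and 1,3,5-trimethoxybenzene (excess) with TFAA and catalytic H3PO4 in CH2Cl2 at 0 °C to rt should give 2-[4-(benzyloxy)-2,6-dimethoxyphenyl]-1-(2,4,6-trimethoxyphenyl)ethan-1-one F3, for which no regiochemical question arises. MgI2·OEt2 in toluene at 80 °C should then remove only the methyl group of one methoxy ortho to the ketone, through a magnesium chelate, sparing the benzyl ether and giving 7.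

Step 6. Acyl transfer to the crowded benzylic carbon, flanked by the 2,6-dimethoxyaryl group, may be slow, so that the ester is merely cleaved back to the phenol, or the congested diketone may resist dehydration. The fallback sets out from 7 and comes back at 11, replacing steps 5 and 6 by condensation with an aldehyde and dehydrogenation. Ketone 7 and 4-(propan-2-yloxy)benzaldehyde with piperidine in EtOH at reflux should undergo Knoevenagel condensation and oxa-Michael ring closure to racemic trans-3-[4-(benzyloxy)-2,6-dimethoxyphenyl]-5,7-dimethoxy-2-[4-(propan-2-yloxy)phenyl]chroman-4-one F4. The aldehyde is a smaller and more reactive electrophile than the tethered ester, and the ring closure drives the reversible condensation forward. DDQ in dioxane at reflux should then dehydrogenate C2–C3, erasing both stereocentres, to give 11.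

Further compounds
F1 | step 8 | 3-(3-acetyl-4-hydroxy-2,6-dimethoxyphenyl)-5,7-dimethoxy-2-[4-(propan-2-yloxy)phenyl]-4H-chromen-4-one | CC(=O)c1c(O)cc(OC)c(-c2c(-c3ccc(OC(C)C)cc3)oc3cc(OC)cc(OC)c3c2=O)c1OC
F2 | step 8 | 3-{4-hydroxy-2,6-dimethoxy-3-[(2E)-3-(4-methoxyphenyl)prop-2-enoyl]phenyl}-5,7-dimethoxy-2-[4-(propan-2-yloxy)phenyl]-4H-chromen-4-one | COc1ccc(/C=C/C(=O)c2c(O)cc(OC)c(-c3c(-c4ccc(OC(C)C)cc4)oc4cc(OC)cc(OC)c4c3=O)c2OC)cc1
F3 | step 4 | 2-[4-(benzyloxy)-2,6-dimethoxyphenyl]-1-(2,4,6-trimethoxyphenyl)ethan-1-one | COc1cc(OC)c(C(=O)Cc2c(OC)cc(OCc3ccccc3)cc2OC)c(OC)c1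
F4 | step 6 | trans-3-[4-(benzyloxy)-2,6-dimethoxyphenyl]-5,7-dimethoxy-2-[4-(propan-2-yloxy)phenyl]chroman-4-one (racemic, one enantiomer drawn) | COc1cc(OC)c2c(c1)O[C@@H](c1ccc(OC(C)C)cc1)[C@H](c1c(OC)cc(OCc3ccccc3)cc1OC)C2=O
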